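**Plan**
- Retrosynthesis: the four benzyl ethers, the 3‑O‑methyl group and the C3–O bond are removed first, leaving a 3‑unsubstituted flavone. Its C4–C4a acyl–aryl bond is cut next, then the O1–C2 vinyl ether bond, then the CH2–C8 bond of the diarylmethane, and last the CH2–Cl, O‑alkyl and acyl–aryl bonds of the dihydrochalcone ring.
- Forward: the dihydrochalcone ring is built and armed with a chloromethyl group (steps 1–4), joined through the CH2 bridge to 3,5‑bis(benzyloxy)phenol (step 5), the phenol is vinylated with ethyl phenylpropiolate and the ester saponified (steps 6–7). The pyranone, the only ring formed in the route, closes in step 8, and C3 oxygenation, O‑methylation and debenzylation finish the synthesis (steps 9–11).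
- Enabling feature: the carbonyl carbon C4 is bonded to C4a, which lies ortho to C8a–O1 and ortho/para to the oxygens on C5 and C7, so it is the natural site for acylation by a chain tethered to O1. C8, the other carbon ortho to O1, carries the bridge, and O1 is the only oxygen of that ring left as a free phenol before vinylation.
- Stereochemistry: the target has no stereocentre. The only stereochemical element is the Z geometry of the aryloxyacrylate (anti addition in step 6), which is absorbed into the aromatic pyranone.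

Key step: step 8

Assumption: the target contains no stereocentre and no stereogenic double bond, so it is a single achiral compound and the question of enantiomers does not arise.

**Route**

Step 1
Reactants: 1 2,4,6-trihydroxytoluene; 2 3-phenylpropanoyl chloride
Product: 3 1-(2,4,6-trihydroxy-3-methylphenyl)-3-phenylpropan-1-one
Conditions: AlCl3 (3.5 equiv), PhNO2–CH2Cl2, 0 → 50 °C; ice/HCl
Reagents that add atoms: none
Why: Friedel–Crafts C‑acylation of a phloroglucinol, in which the two free ring positions of 1 are equivalent and the first acyl group deactivates the ring toward a second, so a single mono‑ketone is expected.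

Step 2
Reactants: 3 1-(2,4,6-trihydroxy-3-methylphenyl)-3-phenylpropan-1-one
Product: 4 1-(2,6-dihydroxy-4-methoxy-3-methylphenyl)-3-phenylpropan-1-one
Conditions: Me2SO4 (1.05 equiv), K2CO3 (1.0 equiv), acetone, rt → 40 °C
Reagents that add atoms: dimethyl sulfate, COS(=O)(=O)OC
Why: Williamson O‑methylation under stoichiometric control, relying on the hydroxyl para to the ketone being the most acidic while the two ortho hydroxyls are held back by hydrogen bonding to the carbonyl.

Step 3
Reactants: 4 1-(2,6-dihydroxy-4-methoxy-3-methylphenyl)-3-phenylpropan-1-one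
Product: 5 1-[2,6-bis(benzyloxy)-4-methoxy-3-methylphenyl]-3-phenylpropan-1-one
Conditions: BnBr (2.6 equiv), K2CO3 (3 equiv), cat. Bu4NI, DMF, 70 °C
Reagents that add atoms: benzyl bromide, BrCc1ccccc1
Why: Williamson benzylation of the two chelated phenols, which needs heating in DMF but uses a base too weak to enolise the hindered ketone.

Step 4
Reactants: 5 1-[2,6-bis(benzyloxy)-4-methoxy-3-methylphenyl]-3-phenylpropan-1-one
Product: 6 1-[2,6-bis(benzyloxy)-3-(chloromethyl)-4-methoxy-5-methylphenyl]-3-phenylpropan-1-one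
Conditions: (CH2O)n (3 equiv), HCl (g), 1,4-dioxane, 10 → 20 °C; cold aqueous work-up, used crude
Reagents that add atoms: paraformaldehyde (as formaldehyde), C=O; hydrogen chloride, Cl
Why: Blanc chloromethylation at the single free ring position, which is ortho to the methoxy and one benzyloxy group and para to the other and should therefore react without a Lewis acid, under conditions that benzyl aryl ethers tolerate at or below room temperature.

Step 5
Reactants: 6 1-[2,6-bis(benzyloxy)-3-(chloromethyl)-4-methoxy-5-methylphenyl]-3-phenylpropan-1-one; 7 3,5-bis(benzyloxy)phenol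
Product: 9 1-[2,6-bis(benzyloxy)-3-{[2,4-bis(benzyloxy)-6-hydroxyphenyl]methyl}-4-methoxy-5-methylphenyl]-3-phenylpropan-1-one, via sodium 3,5-bis(benzyloxy)phenoxide 8 (not isolated)
Conditions: 7 (2.5 equiv), NaH (2.5 equiv), toluene, 0 °C → rt; then 6, toluene, rt → 60 °C; aq. NH4Cl
Reagents that add atoms: none
Why: ortho‑selective C‑benzylation of a sodium phenoxide in a non‑polar solvent (Claisen‑type C‑alkylation), where the tight ion pair shields oxygen and sodium–chloride coordination delivers the benzylic carbon to one of the two equivalent ortho carbons, while the excess phenoxide limits double alkylation.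

Step 6
Reactants: 9 1-[2,6-bis(benzyloxy)-3-{[2,4-bis(benzyloxy)-6-hydroxyphenyl]methyl}-4-methoxy-5-methylphenyl]-3-phenylpropan-1-one; 10 ethyl 3-phenylprop-2-ynoate (ethyl phenylpropiolate)
Product: 11 ethyl (2Z)-3-[3,5-bis(benzyloxy)-2-{[2,4-bis(benzyloxy)-6-methoxy-5-methyl-3-(3-phenylpropanoyl)phenyl]methyl}phenoxy]-3-phenylprop-2-enoate
Conditions: 10 (1.5 equiv), K2CO3 (0.5 equiv), DMF, 80 °C
Reagents that add atoms: none
Why: base‑catalysed oxa‑Michael addition of the only free phenol to the ynoate (first half of the Ruhemann flavone synthesis), in which anti addition should place the aryloxy group and the ester cis to each other (Z).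

Step 7
Reactants: 11 ethyl (2Z)-3-[3,5-bis(benzyloxy)-2-{[2,4-bis(benzyloxy)-6-methoxy-5-methyl-3-(3-phenylpropanoyl)phenyl]methyl}phenoxy]-3-phenylprop-2-enoate
Product: 12 (2Z)-3-[3,5-bis(benzyloxy)-2-{[2,4-bis(benzyloxy)-6-methoxy-5-methyl-3-(3-phenylpropanoyl)phenyl]methyl}phenoxy]-3-phenylprop-2-enoic acid
Conditions: LiOH·H2O (3 equiv), THF–MeOH–H2O, 40 °C; then cold 1 M HCl to pH 3
Reagents that add atoms: lithium hydroxide, [Li+].[OH-]
Why: ester saponification by acyl–oxygen cleavage under mild conditions, with the β‑phenyl group hindering conjugate attack on the enol ether and the benzyl ethers and ketone inert to hydroxide.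

Step 8
Reactants: 12 (2Z)-3-[3,5-bis(benzyloxy)-2-{[2,4-bis(benzyloxy)-6-methoxy-5-methyl-3-(3-phenylpropanoyl)phenyl]methyl}phenoxy]-3-phenylprop-2-enoic acid
Product: 14 5,7-bis(benzyloxy)-8-{[2,4-bis(benzyloxy)-6-methoxy-5-methyl-3-(3-phenylpropanoyl)phenyl]methyl}-2-phenyl-4H-chromen-4-one, via mixed trifluoroacetic anhydride 13 (not isolated)
Conditions: (CF3CO)2O (3 equiv), CH2Cl2, 0 °C → rt; aq. NaHCO3
Reagents that add atoms: none
Why: Trifluoroacetic anhydride turns acid 12 into the mixed anhydride 13, whose acyl carbon (the future C4) is attacked by the ring carbon ortho to the vinyloxy oxygen (the future C4a), and loss of a proton from the Wheland intermediate restores the arene and gives the pyranone. The closest known reaction is the Ruhemann flavone synthesis (cyclodehydration of β‑aryloxycinnamic acids), run here as a TFAA‑mediated intramolecular Friedel–Crafts acylation of the kind used for activated aryloxy acids. The six‑membered ring (O1, C2, C3, C4, C4a, C8a) closes in the 6‑exo‑trig mode at the acyl carbon, the Z geometry holding the acyl group next to the aryloxy ring. No stereocentre is formed. The step needs closure at C4a only, and the substrate secures it: the other carbon ortho to the vinyloxy oxygen carries the bridge, the attacked carbon is also ortho and para to the two benzyloxy groups, and the hexasubstituted dihydrochalcone ring has no free position. The Lewis‑acid‑free conditions should spare the four benzyl ethers and the ketone, and any E isomer present is expected to equilibrate through reversible C‑protonation of the enol ether.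

Step 9
Reactants: 14 5,7-bis(benzyloxy)-8-{[2,4-bis(benzyloxy)-6-methoxy-5-methyl-3-(3-phenylpropanoyl)phenyl]methyl}-2-phenyl-4H-chromen-4-one
Product: 16 5,7-bis(benzyloxy)-8-{[2,4-bis(benzyloxy)-6-methoxy-5-methyl-3-(3-phenylpropanoyl)phenyl]methyl}-3-hydroxy-2-phenyl-4H-chromen-4-one, via flavone 2,3-epoxide 15 (not isolated)
Conditions: DMDO (ca. 0.08 M in acetone, 3 equiv), CH2Cl2, 0 °C → rt, dark; evaporate; then TsOH·H2O (10 mol %), CH2Cl2, rt
Reagents that add atoms: dimethyldioxirane, CC1(C)OO1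
Why: electrophilic epoxidation of the enol‑ether‑like C2=C3 bond by dimethyldioxirane under neutral conditions, followed by acid‑catalysed opening at C2 and tautomerisation (the known flavone‑to‑flavonol conversion), in which the two stereocentres of the necessarily cis‑fused racemic epoxide are lost again.

Step 10
Reactants: 16 5,7-bis(benzyloxy)-8-{[2,4-bis(benzyloxy)-6-methoxy-5-methyl-3-(3-phenylpropanoyl)phenyl]methyl}-3-hydroxy-2-phenyl-4H-chromen-4-one
Product: 17 5,7-bis(benzyloxy)-8-{[2,4-bis(benzyloxy)-6-methoxy-5-methyl-3-(3-phenylpropanoyl)phenyl]methyl}-3-methoxy-2-phenyl-4H-chromen-4-one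
Conditions: MeI (3 equiv), K2CO3 (2 equiv), acetone, 45 °C
Reagents that add atoms: iodomethane, CI
Why: Williamson O‑methylation of the only free hydroxyl, the acidic enolic 3‑OH, with a carbonate base that does not enolise the dihydrochalcone ketone.

Step 11
Reactants: 17 5,7-bis(benzyloxy)-8-{[2,4-bis(benzyloxy)-6-methoxy-5-methyl-3-(3-phenylpropanoyl)phenyl]methyl}-3-methoxy-2-phenyl-4H-chromen-4-one
Product: 18 8-{[2,4-dihydroxy-6-methoxy-5-methyl-3-(3-phenylpropanoyl)phenyl]methyl}-5,7-dihydroxy-3-methoxy-2-phenyl-4H-chromen-4-one (CNP0280022.0)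
Conditions: H2 (1 atm), 10% Pd/C, EtOAc–MeOH, rt; stopped after uptake of four equivalents
Reagents that add atoms: none
Why: catalytic hydrogenolysis of the four benzyl aryl ethers, under which the tetrasubstituted C2=C3 bond, the hindered aryl ketone and the diarylmethane bridge should not be reduced at atmospheric pressure and room temperature.

**Compound list**
1 | 2,4,6-trihydroxytoluene (2-methylbenzene-1,3,5-triol) | Cc1c(O)cc(O)cc1O | starting material
2 | 3-phenylpropanoyl chloride | O=C(Cl)CCc1ccccc1 | starting material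
3 | 1-(2,4,6-trihydroxy-3-methylphenyl)-3-phenylpropan-1-one | Cc1c(O)cc(O)c(C(=O)CCc2ccccc2)c1O | intermediate
4 | 1-(2,6-dihydroxy-4-methoxy-3-methylphenyl)-3-phenylpropan-1-one | COc1cc(O)c(C(=O)CCc2ccccc2)c(O)c1C | intermediate
5 | 1-[2,6-bis(benzyloxy)-4-methoxy-3-methylphenyl]-3-phenylpropan-1-one | COc1cc(OCc2ccccc2)c(C(=O)CCc2ccccc2)c(OCc2ccccc2)c1C | intermediate
6 | 1-[2,6-bis(benzyloxy)-3-(chloromethyl)-4-methoxy-5-methylphenyl]-3-phenylpropan-1-one | COc1c(C)c(OCc2ccccc2)c(C(=O)CCc2ccccc2)c(OCc2ccccc2)c1CCl | intermediate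
7 | 3,5-bis(benzyloxy)phenol | Oc1cc(OCc2ccccc2)cc(OCc2ccccc2)c1 | starting material
8 | sodium 3,5-bis(benzyloxy)phenoxide | [Na+].[O-]c1cc(OCc2ccccc2)cc(OCc2ccccc2)c1 | intermediate
9 | 1-[2,6-bis(benzyloxy)-3-{[2,4-bis(benzyloxy)-6-hydroxyphenyl]methyl}-4-methoxy-5-methylphenyl]-3-phenylpropan-1-one | COc1c(C)c(OCc2ccccc2)c(C(=O)CCc2ccccc2)c(OCc2ccccc2)c1Cc1c(O)cc(OCc2ccccc2)cc1OCc1ccccc1 | intermediate
10 | ethyl 3-phenylprop-2-ynoate (ethyl phenylpropiolate) | CCOC(=O)C#Cc1ccccc1 | starting material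
11 | ethyl (2Z)-3-[3,5-bis(benzyloxy)-2-{[2,4-bis(benzyloxy)-6-methoxy-5-methyl-3-(3-phenylpropanoyl)phenyl]methyl}phenoxy]-3-phenylprop-2-enoate | COc1c(C)c(OCc2ccccc2)c(C(=O)CCc2ccccc2)c(OCc2ccccc2)c1Cc1c(OCc2ccccc2)cc(OCc2ccccc2)cc1O/C(c1ccccc1)=C\C(=O)OCC | intermediate
12 | (2Z)-3-[3,5-bis(benzyloxy)-2-{[2,4-bis(benzyloxy)-6-methoxy-5-methyl-3-(3-phenylpropanoyl)phenyl]methyl}phenoxy]-3-phenylprop-2-enoic acid | COc1c(C)c(OCc2ccccc2)c(C(=O)CCc2ccccc2)c(OCc2ccccc2)c1Cc1c(OCc2ccccc2)cc(OCc2ccccc2)cc1O/C(c1ccccc1)=C\C(=O)O | intermediate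
13 | mixed anhydride of acid 12 with trifluoroacetic acid, (2Z) | COc1c(C)c(OCc2ccccc2)c(C(=O)CCc2ccccc2)c(OCc2ccccc2)c1Cc1c(OCc2ccccc2)cc(OCc2ccccc2)cc1O/C(c1ccccc1)=C\C(=O)OC(=O)C(F)(F)F | intermediate
14 | 5,7-bis(benzyloxy)-8-{[2,4-bis(benzyloxy)-6-methoxy-5-methyl-3-(3-phenylpropanoyl)phenyl]methyl}-2-phenyl-4H-chromen-4-one | COc1c(C)c(OCc2ccccc2)c(C(=O)CCc2ccccc2)c(OCc2ccccc2)c1Cc1c(OCc2ccccc2)cc(OCc2ccccc2)c2c(=O)cc(-c3ccccc3)oc12 | intermediate
15 | racemic cis-fused 2,3-epoxide of flavone 14 (1a-phenyl-1a,7a-dihydro-7H-oxireno[2,3-b]chromen-7-one core; one enantiomer drawn) | COc1c(C)c(OCc2ccccc2)c(C(=O)CCc2ccccc2)c(OCc2ccccc2)c1Cc1c(OCc2ccccc2)cc(OCc2ccccc2)c2c1O[C@@]1(c3ccccc3)O[C@H]1C2=O | intermediate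
16 | 5,7-bis(benzyloxy)-8-{[2,4-bis(benzyloxy)-6-methoxy-5-methyl-3-(3-phenylpropanoyl)phenyl]methyl}-3-hydroxy-2-phenyl-4H-chromen-4-one | COc1c(C)c(OCc2ccccc2)c(C(=O)CCc2ccccc2)c(OCc2ccccc2)c1Cc1c(OCc2ccccc2)cc(OCc2ccccc2)c2c(=O)c(O)c(-c3ccccc3)oc12 | intermediate
17 | 5,7-bis(benzyloxy)-8-{[2,4-bis(benzyloxy)-6-methoxy-5-methyl-3-(3-phenylpropanoyl)phenyl]methyl}-3-methoxy-2-phenyl-4H-chromen-4-one | COc1c(C)c(OCc2ccccc2)c(C(=O)CCc2ccccc2)c(OCc2ccccc2)c1Cc1c(OCc2ccccc2)cc(OCc2ccccc2)c2c(=O)c(OC)c(-c3ccccc3)oc12 | intermediate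
18 | 8-{[2,4-dihydroxy-6-methoxy-5-methyl-3-(3-phenylpropanoyl)phenyl]methyl}-5,7-dihydroxy-3-methoxy-2-phenyl-4H-chromen-4-one (CNP0280022.0) | COc1c(C)c(O)c(C(=O)CCc2ccccc2)c(O)c1Cc1c(O)cc(O)c2c(=O)c(OC)c(-c3ccccc3)oc12 | target

**Step count**
Total: 11 steps. Longest linear sequence: 11 steps (from 1; compounds 2, 7 and 10 are bought).

**Steps most likely to fail**

Step 5. O‑benzylation or attack at the para carbon of the phenoxide may compete with ortho attack, or the hindered, easily ionised chloride may decompose before it is captured. The fallback sets out from 6 (with 7) and returns at 9. The chloride is oxidised with N‑methylmorpholine N‑oxide in MeCN to 2,4-bis(benzyloxy)-6-methoxy-5-methyl-3-(3-phenylpropanoyl)benzaldehyde F1. The bromomagnesium phenoxide of 7 (EtMgBr, toluene–CH2Cl2) should then add to the aldehyde through its ortho carbon only, within a magnesium chelate (Casiraghi ortho‑hydroxyalkylation), giving racemic 1-[2,6-bis(benzyloxy)-3-{[2,4-bis(benzyloxy)-6-hydroxyphenyl](hydroxy)methyl}-4-methoxy-5-methylphenyl]-3-phenylpropan-1-one F2. Ionic hydrogenation of this doubly activated benzylic alcohol (Et3SiH, TFA, CH2Cl2, −20 °C) would deliver 9.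

Step 8. The liberated acid may cleave the vinyl ether or a benzyl ether, the electron‑rich rings may be trifluoroacetylated before closure, or an E isomer may fail to equilibrate. The fallback sets out from 9 and returns at 14, making the C4–C4a bond first and O1–C2 last. Ortho‑specific formylation of the phenol (MgCl2, Et3N, paraformaldehyde, MeCN, reflux) should give 4,6-bis(benzyloxy)-3-{[2,4-bis(benzyloxy)-6-methoxy-5-methyl-3-(3-phenylpropanoyl)phenyl]methyl}-2-hydroxybenzaldehyde F3. Lithium phenylacetylide (THF, −78 °C, where the di‑ortho‑substituted ketone should stay untouched) would add to the aldehyde to give the racemic propargylic alcohol 1-[2,6-bis(benzyloxy)-3-{[2,4-bis(benzyloxy)-6-hydroxy-5-(1-hydroxy-3-phenylprop-2-yn-1-yl)phenyl]methyl}-4-methoxy-5-methylphenyl]-3-phenylpropan-1-one F4. MnO2 in CH2Cl2 would oxidise it to the ynone 1-[2,6-bis(benzyloxy)-3-{[2,4-bis(benzyloxy)-6-hydroxy-5-(3-phenylprop-2-ynoyl)phenyl]methyl}-4-methoxy-5-methylphenyl]-3-phenylpropan-1-one F5. Amine‑mediated 6‑endo oxa‑Michael cyclisation (Et2NH, EtOH, rt) would then close the pyranone to 14.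

Step 9. Oxidation of benzylic C–H bonds (benzyl ethers, bridge methylene) or of the electron‑rich rings may overtake the slow epoxidation of the vinylogous ester. The fallback sets out from 14 and returns at 16. C3 is deprotonated with LDA (3.2 equiv, THF, −78 °C; the first equivalent is consumed by the α‑methylene of the dihydrochalcone ketone) and the anion trapped with B(OMe)3 to give dimethyl [5,7-bis(benzyloxy)-8-{[2,4-bis(benzyloxy)-6-methoxy-5-methyl-3-(3-phenylpropanoyl)phenyl]methyl}-4-oxo-2-phenyl-4H-chromen-3-yl]boronate F6. This is oxidised in the same flask with H2O2/AcOH to flavonol 16 (known C3 lithiation–borylation–oxidation of flavones).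

**Further compounds**
F1 | step 5 | 2,4-bis(benzyloxy)-6-methoxy-5-methyl-3-(3-phenylpropanoyl)benzaldehyde | COc1c(C)c(OCc2ccccc2)c(C(=O)CCc2ccccc2)c(OCc2ccccc2)c1C=O
F2 | step 5 | racemic 1-[2,6-bis(benzyloxy)-3-{[2,4-bis(benzyloxy)-6-hydroxyphenyl](hydroxy)methyl}-4-methoxy-5-methylphenyl]-3-phenylpropan-1-one | COc1c(C)c(OCc2ccccc2)c(C(=O)CCc2ccccc2)c(OCc2ccccc2)c1C(O)c1c(O)cc(OCc2ccccc2)cc1OCc1ccccc1
F3 | step 8 | 4,6-bis(benzyloxy)-3-{[2,4-bis(benzyloxy)-6-methoxy-5-methyl-3-(3-phenylpropanoyl)phenyl]methyl}-2-hydroxybenzaldehyde | COc1c(C)c(OCc2ccccc2)c(C(=O)CCc2ccccc2)c(OCc2ccccc2)c1Cc1c(O)c(C=O)c(OCc2ccccc2)cc1OCc1ccccc1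
F4 | step 8 | racemic 1-[2,6-bis(benzyloxy)-3-{[2,4-bis(benzyloxy)-6-hydroxy-5-(1-hydroxy-3-phenylprop-2-yn-1-yl)phenyl]methyl}-4-methoxy-5-methylphenyl]-3-phenylpropan-1-one | COc1c(C)c(OCc2ccccc2)c(C(=O)CCc2ccccc2)c(OCc2ccccc2)c1Cc1c(O)c(C(O)C#Cc2ccccc2)c(OCc2ccccc2)cc1OCc1ccccc1
F5 | step 8 | 1-[2,6-bis(benzyloxy)-3-{[2,4-bis(benzyloxy)-6-hydroxy-5-(3-phenylprop-2-ynoyl)phenyl]methyl}-4-methoxy-5-methylphenyl]-3-phenylpropan-1-one | COc1c(C)c(OCc2ccccc2)c(C(=O)CCc2ccccc2)c(OCc2ccccc2)c1Cc1c(O)c(C(=O)C#Cc2ccccc2)c(OCc2ccccc2)cc1OCc1ccccc1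
F6 | step 9 | dimethyl [5,7-bis(benzyloxy)-8-{[2,4-bis(benzyloxy)-6-methoxy-5-methyl-3-(3-phenylpropanoyl)phenyl]methyl}-4-oxo-2-phenyl-4H-chromen-3-yl]boronate | COc1c(C)c(OCc2ccccc2)c(C(=O)CCc2ccccc2)c(OCc2ccccc2)c1Cc1c(OCc2ccccc2)cc(OCc2ccccc2)c2c(=O)c(B(OC)OC)c(-c3ccccc3)oc12
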